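The trap at this bench was to tune the dissolution of the crystals before asking whether crystals formed at all.

    starting material + enzyme ⇌ starting complex (K1 = 96 /M, k1 = 42000 /M/s)
    crystals ⇌ product, rate k2*(cs2 - [product]) while solid is left; crystals form when [product] > cs2 (cs2 = 8.5 mM, k2 = 0.82 /min)
    ternary complex → enzyme + product (k3 = 830 /min)
    second substrate + starting complex ⇌ ternary complex (K4 = 6.9 /M, k4 = 19000 /M/s)

starting material 10 mM; second substrate 50.0 mM; enzyme 1.4 µM; time 8.0 min

* how much product and crystals together there is at 8.0 min, in percent of the starting material charged
* concentration of product in solution at 4.0 min, in percent of saturation
* the change that raises the amount of product and crystals together at 8.0 min, in percent of the starting material charged most ("none" if none brings more than 2 percentage points) (violet / blue / green / red / none)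
* amount of product and crystals together at 8.0 min, in percent of the starting material charged, after green

- for product the crystals are counted in
- as a solid, counted per litre of solution: crystals
- run time (flask): 8.0 min

My note for the next shift began with what I froze. Starting material and second substrate each stood far above the enzyme, so I held c(starting material) and c(second substrate) at their charges. Ternary complex fell back at 1.65 × 10⁵ /min, faster than it released product at 830 /min, which made release the slow, rate-limiting step and let the enzyme sit in binding equilibrium. Its forms then weighed one for free enzyme, 0.960 for starting complex and 0.331 for ternary complex. That gave the ternary share, the fraction of the enzyme held as ternary complex: 14.5 %.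

Turnover was the release constant times the enzyme charge times that share, 0.168 mM/min. So I told them to expect 13.4 % of the charge as product at 8.0 min, and 7.91 % of saturation at 4.0 min. Leave solubility and dissolution coefficient alone: 1.34 mM is less than 8.5 mM. In my reckoning green doubled turnover, while blue lifted the share to 25.3 %, a smaller gain. Green by my reckoning gave 26.9 %.

The forecast stood lower than my frozen figures: 12.8 % (12.3 % to 13.3 %), 7.7 % (7.3 % to 8.1 %), green as best and 24.5 % (23.5 % to 25.3 %) after it, on the ground that “Rate is strictly proportional to enzyme”.

The simulation gave 12.8 % and 7.67 %, with crystals at 0 %. The best change was green, which gained 12 percentage points, more than the 9.1 points of blue, and reached 24.5 %; how little product dissolves made no difference.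

The charged flask stood at 12.8 % because ternary complex returned to second substrate and starting complex, and because the reading came at 8.0 min and not at 80.0 min: the run without that return gave 82.8 %, the longer run 81.9 %. At 0.800 min the ternary complex held 14.2 % of the enzyme, against my 14.5 %. The neighbour flask charged with 0.0056 mM of enzyme ended with a share of 9.73 %; the mean of that and 14.5 %, multiplied by the release constant, that charge and the time, gives 45.0 %, and that flask read 44.7 %.

(The constants were set for the occasion; no experiment stands behind them.)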